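**Plan**
- Retrosynthesis: the O1 isovalerate and the O7 p-coumarate come off first and C11 returns to a methyl ester; the dihydropyran is then cut at C4–C5, C1–C9 and O2–C1.
- Enabling feature: C1–O2–C3=C4(–C11) of the dihydropyran is one masked diformylacetate unit. Its end carbons C1 and C4 sit on C9 and C5 of the cyclopentane, both on the α face, trans to O7 and C10. This is the footprint of an enol–alkene [2+2], retro-aldol opening and lactol closure.
- Forward: L-erythrulose supplies C10–C8–C7–C6; a vinyl Grignard adds C9, an epoxide opening adds C5, and ring-closing metathesis closes the cyclopentene. The photoannulation then closes the dihydropyran; reduction of C11 and two acylations finish.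
- Stereochemistry: C7 from L-erythrulose; C8 by chelation-controlled Grignard addition beside C7; C5 and C9 by α-face photocycloaddition opposite the β groups on C7 and C8; C1 by anomeric equilibration of the lactol before acylation.

Key step: step 10

Remark: iridoid numbering is used for all compounds, acyclic ones included (C1 acetal carbon, O2, C3=C4, C5/C9 ring fusion, C6, C7, C8, C10 on C8, C11 on C4). β is the face of H5 and H9. Lactols are written as the 1β-hydroxy anomers expected at equilibrium.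

**Route**

Step 1
Reactants: 1 L-erythrulose
Product: 2 3,4-O-isopropylidene-L-erythrulose
Conditions: 2,2-dimethoxypropane, CSA (cat.), acetone, 0 °C to rt
Reagents that add atoms: 2,2-dimethoxypropane COC(C)(C)OC
Why: Acid-catalysed transketalisation should place the isopropylidene group on the vicinal 3,4-diol as the five-membered dioxolane and leave the primary hydroxyl beside the ketone free, the C3 stereocentre (the later C7) not being touched.

Step 2
Reactants: 2 3,4-O-isopropylidene-L-erythrulose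
Product: 3 1-O-(tert-butyldiphenylsilyl)-3,4-O-isopropylidene-L-erythrulose
Conditions: TBDPSCl, imidazole, DMF, 0 °C to rt
Reagents that add atoms: tert-butyl(chloro)diphenylsilane CC(C)(C)[Si](Cl)(c1ccccc1)c1ccccc1
Why: Imidazole-mediated silylation of the primary alcohol is routine, and the bulky, weakly basic silyl ether keeps this oxygen out of magnesium chelates in the next step.

Step 3
Reactants: 3 1-O-(tert-butyldiphenylsilyl)-3,4-O-isopropylidene-L-erythrulose
Product: 4 (2R)-1-[(tert-butyldiphenylsilyl)oxy]-2-[(4S)-2,2-dimethyl-1,3-dioxolan-4-yl]but-3-en-2-ol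
Conditions: CH2=CHMgBr (1.5 equiv), Et2O–THF, −78 °C; aq. NH4Cl
Reagents that add atoms: vinylmagnesium bromide C=C[Mg]Br
Why: Chelation-controlled Grignard addition (Cram cyclic model): magnesium bridges the ketone oxygen and the dioxolane oxygen on the α-carbon, and vinyl should enter from the side of the α-hydrogen, which sets the tertiary carbinol C8 as 2R relative to the pool-derived C7.

Step 4
Reactants: 4 (2R)-1-[(tert-butyldiphenylsilyl)oxy]-2-[(4S)-2,2-dimethyl-1,3-dioxolan-4-yl]but-3-en-2-ol
Product: 5 (2S,3R)-3-{[(tert-butyldiphenylsilyl)oxy]methyl}pent-4-ene-1,2,3-triol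
Conditions: AcOH–H2O (4:1), 40 °C
Reagents that add atoms: none
Why: Acid hydrolysis of the terminal acetonide in aqueous acetic acid should spare the primary TBDPS ether and the tertiary allylic alcohol, whose ionisation is disfavoured by two oxygen-bearing neighbours.

Step 5
Reactants: 5 (2S,3R)-3-{[(tert-butyldiphenylsilyl)oxy]methyl}pent-4-ene-1,2,3-triol
Product: 7 (2R)-1-[(tert-butyldiphenylsilyl)oxy]-2-[(2S)-oxiran-2-yl]but-3-en-2-ol, via primary tosylate 6 (not isolated)
Conditions: TsCl (1.05 equiv), Et3N, Bu2SnO (2 mol %), CH2Cl2, 0 °C; then K2CO3, MeOH, 0 °C, short contact time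
Reagents that add atoms: none
Why: Tin-acetal-mediated sulfonylation picks the primary hydroxyl of the 1,2-diol and carbonate then drives an intramolecular Williamson closure (3-exo-tet) by the C7 oxygen, so the C7–O bond is never broken and its configuration is retained.

Step 6
Reactants: 7 (2R)-1-[(tert-butyldiphenylsilyl)oxy]-2-[(2S)-oxiran-2-yl]but-3-en-2-ol
Product: 8 (3R,4S)-3-{[(tert-butyldiphenylsilyl)oxy]methyl}hepta-1,6-diene-3,4-diol
Conditions: CH2=CHMgBr (3 equiv), CuI (15 mol %), THF, −40 to −20 °C; aq. NH4Cl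
Reagents that add atoms: vinylmagnesium bromide C=C[Mg]Br
Why: Copper-catalysed Grignard opening of a terminal epoxide takes place by SN2 attack at the unsubstituted carbon C6 and leaves C7 and C8 untouched, one equivalent of reagent being spent on the tertiary hydroxyl.

Step 7
Reactants: 8 (3R,4S)-3-{[(tert-butyldiphenylsilyl)oxy]methyl}hepta-1,6-diene-3,4-diol
Product: 9 (1S,2R)-2-{[(tert-butyldiphenylsilyl)oxy]methyl}cyclopent-3-ene-1,2-diol
Conditions: second-generation Grubbs catalyst (3 mol %), CH2Cl2 (0.01 M), 40 °C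
Reagents that add atoms: none
Why: Ring-closing metathesis of the 1,6-diene gives the cyclopentene with loss of ethene and tolerates free allylic and homoallylic hydroxyls.

Step 8
Reactants: 9 (1S,2R)-2-{[(tert-butyldiphenylsilyl)oxy]methyl}cyclopent-3-ene-1,2-diol
Product: 10 (1S,2R)-2-{[(tert-butyldiphenylsilyl)oxy]methyl}-2-hydroxycyclopent-3-en-1-yl acetate
Conditions: Ac2O (1.2 equiv), pyridine, DMAP (5 mol %), CH2Cl2, 0 °C
Reagents that add atoms: acetic anhydride CC(=O)OC(C)=O
Why: DMAP-catalysed acetylation distinguishes the secondary C7 hydroxyl from the tertiary C8 hydroxyl, and the acetate later marks O7 off from the lactol oxygen and leaves in the hydride step without an operation of its own.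

Step 9
Reactants: 11 methyl 3,3-dimethoxypropanoate
Product: 13 methyl diformylacetate (chelated enol), via sodium formyl enolate 12 (not isolated)
Conditions: NaH, HCO2Me, Et2O, 0 °C to rt; then 2 M HCl, 0 °C to rt
Reagents that add atoms: methyl formate COC=O; water O
Why: Crossed Claisen formylation of the ester α-carbon with methyl formate followed by acid hydrolysis of the dimethyl acetal should give the formyl malonaldehyde ester, which exists as its chelated enol.

Step 10
Reactants: 10 (1S,2R)-2-{[(tert-butyldiphenylsilyl)oxy]methyl}-2-hydroxycyclopent-3-en-1-yl acetate; 13 methyl diformylacetate (chelated enol)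
Product: 16 lactol methyl ester (1β-OH; 7-OAc; 8α-OH; 10-OTBDPS), via cyclobutanol photoadduct 14 (not isolated), via seco aldehyde enol 15 (not isolated)
Conditions: 13 (4 equiv), hν (medium-pressure Hg lamp, Corex filter, λ > 260 nm), degassed MeCN, 5 °C; then silica gel, CH2Cl2, rt; excess 13 removed with aq. NaHCO3
Reagents that add atoms: none
Why: De Mayo reaction: the photoexcited chelated enol of 13 adds across C5=C9 through a 1,4-diradical that collapses by radical recombination to the cis-fused cyclobutanol 14 (new bonds C4–C5 and C1–C9), and the β-hydroxy carbonyl unit of 14 opens at once by strain-releasing retro-aldol cleavage of C1–C4 to the C1 aldehyde and the enol of the C3 formyl ester (15). The enol oxygen O2 then adds to the C1 aldehyde in a 6-exo-trig hemiacetalisation, which closes the dihydropyran, the only ring kept, with its enol ether conjugated to the C11 ester. The closest known reaction type is the photoannulation of this same diformylacetate enol onto acyloxy- and alkyl-substituted cyclopentenes with spontaneous retro-aldol and lactol formation. C5 and C9 are set by approach to the α face, beside the small C8 hydroxyl and opposite the C8 CH2OTBDPS and C7 acetoxy groups, the four-membered ring being able to fuse only cis; C1 is set afterwards by equilibration of the lactol through 15 to the axial 1β-hydroxy anomer. The step needs regioselectivity, which the substrate secures because the fully substituted enol carbon C4 avoids C9 beside quaternary C8 and bonds to C5, and α-facial selectivity, which the two β substituents secure.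

Step 11
Reactants: 16 lactol methyl ester (1β-OH; 7-OAc; 8α-OH; 10-OTBDPS)
Product: 17 1-O-triethylsilyl acetal of 16
Conditions: TESCl, imidazole, DMAP (cat.), DMF, 0 °C to rt
Reagents that add atoms: chlorotriethylsilane CC[Si](Cl)(CC)CC
Why: Silylation of the hemiacetal hydroxyl (the tertiary C8 hydroxyl is too hindered for the silyl chloride) turns C1 into a silyl acetal that cannot open to the aldehyde under hydride, the 1β configuration of the equilibrated lactol being carried over.

Step 12
Reactants: 17 1-O-triethylsilyl acetal of 16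
Product: 18 1-O-TES-10-O-TBDPS 7,8,11-triol
Conditions: iBu2AlH (6 equiv), CH2Cl2, −78 to −40 °C; aq. potassium sodium tartrate
Reagents that add atoms: none
Why: iBu2AlH reduces the vinylogous carbonate (β-alkoxyacrylate) 1,2 to the C11 allylic alcohol and cleaves the O7 acetate in the same operation, while the silyl acetal and the silyl ether are inert at low temperature.

Step 13
Reactants: 18 1-O-TES-10-O-TBDPS 7,8,11-triol
Product: 19 1-O-TES-10,11-bis-O-TBDPS 7,8-diol
Conditions: TBDPSCl (1.1 equiv), imidazole, CH2Cl2, 0 °C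
Reagents that add atoms: tert-butyl(chloro)diphenylsilane CC(C)(C)[Si](Cl)(c1ccccc1)c1ccccc1
Why: Silylation with the bulky chlorosilane is selective for the primary allylic C11 hydroxyl over the secondary C7 hydroxyl flanked by quaternary C8 and over the tertiary C8 hydroxyl.

Step 14
Reactants: 20 p-coumaric acid
Product: 22 (2E)-3-{4-[(triisopropylsilyl)oxy]phenyl}prop-2-enoic acid, via bis-silyl derivative 21 (not isolated)
Conditions: TIPSCl (2.3 equiv), imidazole, DMF, rt; then K2CO3, MeOH–THF–H2O, 0 °C; aq. HCl to pH 4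
Reagents that add atoms: chlorotri(propan-2-yl)silane CC(C)[Si](Cl)(C(C)C)C(C)C
Why: Exhaustive silylation followed by selective hydrolysis of the much more labile silyl ester is the standard way to a phenol-protected cinnamic acid, and the aryl triisopropylsilyl ether withstands carbonate, DMAP and buffered HF·pyridine.

Step 15
Reactants: 19 1-O-TES-10,11-bis-O-TBDPS 7,8-diol; 22 (2E)-3-{4-[(triisopropylsilyl)oxy]phenyl}prop-2-enoic acid
Product: 23 O7 (4-O-TIPS)-p-coumarate of 19
Conditions: EDC·HCl, DMAP, CH2Cl2, rt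
Reagents that add atoms: none
Why: Steglich esterification acylates the only reactive hydroxyl, the secondary C7 hydroxyl, with retention at C7 and without touching the E double bond, the silyl acetal or the tertiary C8 hydroxyl.

Step 16
Reactants: 23 O7 (4-O-TIPS)-p-coumarate of 19
Product: 24 lactol (1β-OH) with O7 coumarate and C10/C11 TBDPS ethers
Conditions: HF·pyridine, pyridine, THF, 0 °C; aq. NaHCO3; used at once
Reagents that add atoms: none
Why: Buffered HF·pyridine cleaves the triethylsilyl acetal selectively, since a lactol oxygen is the best leaving group on the least hindered silicon, while the TBDPS and aryl TIPS ethers persist, and the freed 1-hydroxy enol ether lactol (isolable like nepetalactol) should settle as the 1β anomer.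

Step 17
Reactants: 24 lactol (1β-OH) with O7 coumarate and C10/C11 TBDPS ethers; 25 isovaleryl chloride
Product: 26 tris-silylated luzonoid A
Conditions: pyridine, DMAP (cat.), CH2Cl2, −20 to 0 °C
Reagents that add atoms: none
Why: Pyridine/DMAP-mediated O-acylation of the lactol, the only acylable hydroxyl left, should deliver the axial 1β ester because the 1β-hydroxy anomer is favoured by the anomeric effect and by avoiding C8, as in natural 1-O-acyl iridoids.

Step 18
Reactants: 26 tris-silylated luzonoid A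
Product: 27 luzonoid A
Conditions: TBAF, AcOH (1:1, 6 equiv), THF, 0 °C to rt
Reagents that add atoms: none
Why: Fluoride desilylation buffered with acetic acid removes the two TBDPS ethers and the aryl TIPS ether while the buffer suppresses O7-to-O10 acyl migration and attack on the C1 acyl acetal.

**Compound list**

1 | L-erythrulose, (3S)-1,3,4-trihydroxybutan-2-one | OC[C@H](O)C(=O)CO | starting material
2 | 3,4-O-isopropylidene-L-erythrulose, 1-[(4S)-2,2-dimethyl-1,3-dioxolan-4-yl]-2-hydroxyethan-1-one | OCC(=O)[C@@H]1COC(C)(C)O1 | intermediate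
3 | 2-[(tert-butyldiphenylsilyl)oxy]-1-[(4S)-2,2-dimethyl-1,3-dioxolan-4-yl]ethan-1-one | CC(C)(C)[Si](c1ccccc1)(c1ccccc1)OCC(=O)[C@@H]1COC(C)(C)O1 | intermediate
4 | (2R)-1-[(tert-butyldiphenylsilyl)oxy]-2-[(4S)-2,2-dimethyl-1,3-dioxolan-4-yl]but-3-en-2-ol | C=C[C@@](O)(CO[Si](c1ccccc1)(c1ccccc1)C(C)(C)C)[C@@H]1COC(C)(C)O1 | intermediate
5 | (2S,3R)-3-{[(tert-butyldiphenylsilyl)oxy]methyl}pent-4-ene-1,2,3-triol | C=C[C@@](O)(CO[Si](c1ccccc1)(c1ccccc1)C(C)(C)C)[C@@H](O)CO | intermediate
6 | (2S,3R)-3-{[(tert-butyldiphenylsilyl)oxy]methyl}-2,3-dihydroxypent-4-en-1-yl 4-methylbenzenesulfonate | C=C[C@@](O)(CO[Si](c1ccccc1)(c1ccccc1)C(C)(C)C)[C@@H](O)COS(=O)(=O)c1ccc(C)cc1 | intermediate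
7 | (2R)-1-[(tert-butyldiphenylsilyl)oxy]-2-[(2S)-oxiran-2-yl]but-3-en-2-ol | C=C[C@@](O)(CO[Si](c1ccccc1)(c1ccccc1)C(C)(C)C)[C@@H]1CO1 | intermediate
8 | (3R,4S)-3-{[(tert-butyldiphenylsilyl)oxy]methyl}hepta-1,6-diene-3,4-diol | C=C[C@@](O)(CO[Si](c1ccccc1)(c1ccccc1)C(C)(C)C)[C@@H](O)CC=C | intermediate
9 | (1S,2R)-2-{[(tert-butyldiphenylsilyl)oxy]methyl}cyclopent-3-ene-1,2-diol | C1C=C[C@@](O)(CO[Si](c2ccccc2)(c2ccccc2)C(C)(C)C)[C@H]1O | intermediate
10 | (1S,2R)-2-{[(tert-butyldiphenylsilyl)oxy]methyl}-2-hydroxycyclopent-3-en-1-yl acetate | C1C=C[C@@](O)(CO[Si](c2ccccc2)(c2ccccc2)C(C)(C)C)[C@H]1OC(C)=O | intermediate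
11 | methyl 3,3-dimethoxypropanoate | COC(CC(=O)OC)OC | starting material
12 | sodium enolate of methyl 2-formyl-3,3-dimethoxypropanoate | COC(OC)C(=C[O-])C(=O)OC.[Na+] | intermediate
13 | methyl diformylacetate, chelated enol (methyl 2-formyl-3-hydroxyprop-2-enoate) | COC(=O)/C(C=O)=C/O | intermediate
14 | cyclobutanol photoadduct: cis-fused bicyclo[3.2.0]heptane with the cyclobutane C1–C4–C5–C9 on the α face, C1 bearing OH, C4 bearing CHO and CO2Me, 7β-OAc, 8α-OH, 8β-CH2OTBDPS | OC1[C@@H]2[C@@](O)(CO[Si](c3ccccc3)(c3ccccc3)C(C)(C)C)[C@@H](OC(C)=O)C[C@@H]2C1(C=O)C(=O)OC | intermediate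
15 | seco aldehyde enol: cyclopentane with the C1 formyl group on C9 and the enol C4(CO2Me)=C3H–OH on C5, both α | O=C[C@@H]1[C@@](O)(CO[Si](c2ccccc2)(c2ccccc2)C(C)(C)C)[C@@H](OC(C)=O)C[C@@H]1C(C(=O)OC)=CO | intermediate
16 | methyl (1R,4aS,6S,7R,7aS)-6-(acetyloxy)-7-{[(tert-butyldiphenylsilyl)oxy]methyl}-1,7-dihydroxy-1,4a,5,6,7,7a-hexahydrocyclopenta[c]pyran-4-carboxylate | O[C@@H]1OC=C(C(=O)OC)[C@H]2C[C@H](OC(C)=O)[C@](O)(CO[Si](c3ccccc3)(c3ccccc3)C(C)(C)C)[C@@H]12 | intermediate
17 | methyl (1S,4aS,6S,7R,7aS)-6-(acetyloxy)-7-{[(tert-butyldiphenylsilyl)oxy]methyl}-7-hydroxy-1-[(triethylsilyl)oxy]-1,4a,5,6,7,7a-hexahydrocyclopenta[c]pyran-4-carboxylate | CC[Si](CC)(CC)O[C@@H]1OC=C(C(=O)OC)[C@H]2C[C@H](OC(C)=O)[C@](O)(CO[Si](c3ccccc3)(c3ccccc3)C(C)(C)C)[C@@H]12 | intermediate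
18 | (1S,4aS,6S,7R,7aS)-7-{[(tert-butyldiphenylsilyl)oxy]methyl}-4-(hydroxymethyl)-1-[(triethylsilyl)oxy]-1,4a,5,6,7,7a-hexahydrocyclopenta[c]pyran-6,7-diol | CC[Si](CC)(CC)O[C@@H]1OC=C(CO)[C@H]2C[C@H](O)[C@](O)(CO[Si](c3ccccc3)(c3ccccc3)C(C)(C)C)[C@@H]12 | intermediate
19 | (1S,4aS,6S,7R,7aS)-4,7-bis{[(tert-butyldiphenylsilyl)oxy]methyl}-1-[(triethylsilyl)oxy]-1,4a,5,6,7,7a-hexahydrocyclopenta[c]pyran-6,7-diol | CC[Si](CC)(CC)O[C@@H]1OC=C(CO[Si](c3ccccc3)(c3ccccc3)C(C)(C)C)[C@H]2C[C@H](O)[C@](O)(CO[Si](c3ccccc3)(c3ccccc3)C(C)(C)C)[C@@H]12 | intermediate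
20 | p-coumaric acid | OC(=O)/C=C/c1ccc(O)cc1 | starting material
21 | triisopropylsilyl (2E)-3-{4-[(triisopropylsilyl)oxy]phenyl}prop-2-enoate | CC(C)[Si](C(C)C)(C(C)C)OC(=O)/C=C/c1ccc(O[Si](C(C)C)(C(C)C)C(C)C)cc1 | intermediate
22 | (2E)-3-{4-[(triisopropylsilyl)oxy]phenyl}prop-2-enoic acid | OC(=O)/C=C/c1ccc(O[Si](C(C)C)(C(C)C)C(C)C)cc1 | intermediate
23 | (1S,4aS,6S,7R,7aS)-4,7-bis{[(tert-butyldiphenylsilyl)oxy]methyl}-7-hydroxy-1-[(triethylsilyl)oxy]-1,4a,5,6,7,7a-hexahydrocyclopenta[c]pyran-6-yl (2E)-3-{4-[(triisopropylsilyl)oxy]phenyl}prop-2-enoate | CC[Si](CC)(CC)O[C@@H]1OC=C(CO[Si](c3ccccc3)(c3ccccc3)C(C)(C)C)[C@H]2C[C@H](OC(=O)/C=C/c3ccc(O[Si](C(C)C)(C(C)C)C(C)C)cc3)[C@](O)(CO[Si](c3ccccc3)(c3ccccc3)C(C)(C)C)[C@@H]12 | intermediate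
24 | (1R,4aS,6S,7R,7aS)-4,7-bis{[(tert-butyldiphenylsilyl)oxy]methyl}-1,7-dihydroxy-1,4a,5,6,7,7a-hexahydrocyclopenta[c]pyran-6-yl (2E)-3-{4-[(triisopropylsilyl)oxy]phenyl}prop-2-enoate | O[C@@H]1OC=C(CO[Si](c3ccccc3)(c3ccccc3)C(C)(C)C)[C@H]2C[C@H](OC(=O)/C=C/c3ccc(O[Si](C(C)C)(C(C)C)C(C)C)cc3)[C@](O)(CO[Si](c3ccccc3)(c3ccccc3)C(C)(C)C)[C@@H]12 | intermediate
25 | isovaleryl chloride (3-methylbutanoyl chloride) | CC(C)CC(=O)Cl | starting material
26 | (1S,4aS,6S,7R,7aS)-4,7-bis{[(tert-butyldiphenylsilyl)oxy]methyl}-7-hydroxy-6-{[(2E)-3-{4-[(triisopropylsilyl)oxy]phenyl}prop-2-enoyl]oxy}-1,4a,5,6,7,7a-hexahydrocyclopenta[c]pyran-1-yl 3-methylbutanoate | CC(C)CC(=O)O[C@@H]1OC=C(CO[Si](c3ccccc3)(c3ccccc3)C(C)(C)C)[C@H]2C[C@H](OC(=O)/C=C/c3ccc(O[Si](C(C)C)(C(C)C)C(C)C)cc3)[C@](O)(CO[Si](c3ccccc3)(c3ccccc3)C(C)(C)C)[C@@H]12 | intermediate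
27 | luzonoid A, (1S,4aS,6S,7R,7aS)-7-hydroxy-4,7-bis(hydroxymethyl)-6-{[(2E)-3-(4-hydroxyphenyl)prop-2-enoyl]oxy}-1,4a,5,6,7,7a-hexahydrocyclopenta[c]pyran-1-yl 3-methylbutanoate | CC(C)CC(=O)O[C@@H]1OC=C(CO)[C@H]2C[C@H](OC(=O)/C=C/c3ccc(O)cc3)[C@](O)(CO)[C@@H]12 | target

**Step count**

Total: 18 steps. Longest linear sequence: 16 steps from L-erythrulose (steps 1–8, 10–13, 15–18); steps 9 and 14 are one-step side branches.

**Steps most likely to fail**

Step 10. The photoannulation may leak to the crossed regioisomer (C4 bonding to C9), may discriminate the two alkene faces incompletely, or may convert slowly while the enol decays photochemically. The fallback makes the cycloaddition intramolecular. Setting out from 10, the C8 hydroxyl (α face, next to C9) would be silylated with iPr2SiCl2 and imidazole and the remaining Si–Cl bond quenched with 13 and Et3N to give the silicon-tethered enol ether F1. Irradiation as in step 10 would then be an intramolecular [2+2] in which the six-membered siloxane ring forces C1 onto C9 from the α face and leaves C4 no partner but C5, giving the tethered cyclobutane F2. HF·pyridine in THF would cut both Si–O bonds (the TBDPS ether reacts far more slowly) and release cyclobutanol 14, where the route is rejoined and continues to 16.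

Step 16. Removal of the anomeric silyl group may be accompanied by loss of the other silyl ethers. The freed electron-rich lactol may also open to the dialdehyde, with β-elimination of the C11 silyloxy group or epimerisation at C9 before it is acylated. The fallback keeps an electron-withdrawing group on C4 until both esters are in place. Setting out from 18, MnO2 in CH2Cl2 would oxidise only the primary allylic C11 alcohol to the C11 enal F3, a vinylogous formate, so no C11 silyl ether is needed. Steglich esterification of the C7 hydroxyl with 22 gives the coumarate F4. HF·pyridine/pyridine removes the anomeric triethylsilyl group to the formyl-stabilised lactol F5, which is as robust as 16. Acylation with 25 gives the isovalerate F6. NaBH4 in THF–iPrOH at −20 °C reduces the formyl group beside the three esters to the C11 alcohol F7. TBAF/AcOH then removes the C10 TBDPS and aryl TIPS groups and gives 27, where the route is rejoined.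

Step 5. Under base the new terminal epoxide may migrate toward C8 by attack of the tertiary C8 alkoxide on C7 (Payne-type equilibration), which would invert C7 and produce a vinyl epoxide. The fallback avoids any epoxide. Setting out from 6 (isolated after the sulfonylation stage), the C7 and C8 hydroxyls would be tied up with 2,2-dimethoxypropane and PPTS as the tosylate acetonide F8, in which no alkoxide can form. Direct SN2 displacement of the primary tosylate with CH2=CHMgBr and catalytic CuI gives the allyl acetonide F9. Aqueous acetic acid then frees the diol and returns to 8.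

**Further compounds**

F1 | step 10 | silicon-tethered enol ether: 10 with O8 joined through Si(iPr)2 to the enol oxygen of 13 | C1C=C[C@@](O[Si](C(C)C)(C(C)C)OC=C(C=O)C(=O)OC)(CO[Si](c2ccccc2)(c2ccccc2)C(C)(C)C)[C@H]1OC(C)=O
F2 | step 10 | tethered cyclobutane: 14 with O1 and O8 bridged by Si(iPr)2 | O3C1[C@@H]2[C@@](O[Si]3(C(C)C)C(C)C)(CO[Si](c4ccccc4)(c4ccccc4)C(C)(C)C)[C@@H](OC(C)=O)C[C@@H]2C1(C=O)C(=O)OC
F3 | step 16 | C11 enal: 18 with C11 oxidised to CHO | CC[Si](CC)(CC)O[C@@H]1OC=C(C=O)[C@H]2C[C@H](O)[C@](O)(CO[Si](c3ccccc3)(c3ccccc3)C(C)(C)C)[C@@H]12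
F4 | step 16 | O7 (4-O-TIPS)-p-coumarate of F3 | CC[Si](CC)(CC)O[C@@H]1OC=C(C=O)[C@H]2C[C@H](OC(=O)/C=C/c3ccc(O[Si](C(C)C)(C(C)C)C(C)C)cc3)[C@](O)(CO[Si](c3ccccc3)(c3ccccc3)C(C)(C)C)[C@@H]12
F5 | step 16 | formyl-stabilised lactol: F4 with free 1β-OH | O[C@@H]1OC=C(C=O)[C@H]2C[C@H](OC(=O)/C=C/c3ccc(O[Si](C(C)C)(C(C)C)C(C)C)cc3)[C@](O)(CO[Si](c3ccccc3)(c3ccccc3)C(C)(C)C)[C@@H]12
F6 | step 16 | 1-O-isovalerate of F5 | CC(C)CC(=O)O[C@@H]1OC=C(C=O)[C@H]2C[C@H](OC(=O)/C=C/c3ccc(O[Si](C(C)C)(C(C)C)C(C)C)cc3)[C@](O)(CO[Si](c3ccccc3)(c3ccccc3)C(C)(C)C)[C@@H]12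
F7 | step 16 | C11 alcohol of F6 (10-O-TBDPS, aryl O-TIPS luzonoid A) | CC(C)CC(=O)O[C@@H]1OC=C(CO)[C@H]2C[C@H](OC(=O)/C=C/c3ccc(O[Si](C(C)C)(C(C)C)C(C)C)cc3)[C@](O)(CO[Si](c3ccccc3)(c3ccccc3)C(C)(C)C)[C@@H]12
F8 | step 5 | tosylate acetonide: 7,8-O-isopropylidene derivative of 6 | C=C[C@]1(CO[Si](c2ccccc2)(c2ccccc2)C(C)(C)C)OC(C)(C)O[C@H]1COS(=O)(=O)c1ccc(C)cc1
F9 | step 5 | allyl acetonide: 7,8-O-isopropylidene derivative of 8 | C=C[C@]1(CO[Si](c2ccccc2)(c2ccccc2)C(C)(C)C)OC(C)(C)O[C@H]1CC=C
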